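Readings and results were generated by integration with constants of no real substance; scatter was added.

Two reagents fall together in this flask.

| flask | starting material | coupling partner | free catalyst | remark |
|---|---|---|---|---|
| green | 0.020 M | 0.021 M | 20 µM | the very flask that is asked about, followed so far |
| flask | 0.020 M | 0.0210 M | 20 µM |  |

- apparent order in coupling partner when 5.0% of the starting material are converted (percent change of the rate of making target for one percent more coupling partner charged)

- green (time / h: target / %, starting material / %): 1.50: 18.0, 81.1; 5.00: 53.7, 46.7; 8.00: 69.7, 27.2; 12.0: 83.5, 15.6; 20.0: 97.4, 2.0; 25.0: 99.7, 0.8; 30.0: 102.2, 0.5

(each reading ± 1 percentage point)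

- the analysis behind the earlier runs scatters by 1 percentage point, standard deviation
- no earlier run changes the charge of coupling partner; that part of a forecast is a guess

Coupling partner exceeds starting material by 0.00100 M in the charge, small against 0.020 M, so in the green run the two concentrations drop nearly in step. The starting-material column can therefore be read as one falling level.

Between 1.50 h and 5.00 h that column loses 0.0983 h⁻¹ of the charge around a mean level of 63.9%. Between 8.00 h and 12.0 h it loses 0.0290 h⁻¹ around 21.4%. The rate thus falls by a factor of 3.39 while the level falls by 2.99.

The logarithm of the first factor over that of the second gives 1.12. This is the joint order, the sum of the orders in the two reagents, and it is a reading that carries the scatter of the column.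

The green run has one charge of coupling partner, so the sum stays unsplit. This reckoning places the order in coupling partner on a scale from 0 to the joint order, and the symmetric case, an even split between the two reagents, marks its middle. My reckoning commits to that even split, 0.558.

The forecast stands lower, at 0.03: “I expect about zero”.

The simulation gives 0.85.

    starting material + free catalyst → catalyst intermediate A (k = 77000 M⁻¹ h⁻¹)
    coupling partner + catalyst intermediate A → catalyst intermediate B (k = 21000 M⁻¹ h⁻¹)
    catalyst intermediate B ⇌ free catalyst + target (K = 0.0170 M, k = 840 h⁻¹)
    2 catalyst intermediate A ⇌ resting dimer, settled at all times (K = 94000 M⁻¹)

That lies above the even split and takes 75.9% of the joint order. With coupling partner as charged, its step runs at 11000 d⁻¹ per catalyst intermediate A, lower than the 37000 d⁻¹ per free catalyst and the 20000 d⁻¹ per catalyst intermediate B of the other two steps. In the flask with twice the coupling partner, the time to that conversion changes by a factor of 0.596, on average over that doubling an order of 0.747, which is 66.7% of the joint order.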